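**Retrosynthetic overview**
1. The 1,2-dioxepane and the hydroperoxide of 20 are taken back to diene 18 (isopropenyl on C28, prenyl on C3) by a cobalt-mediated silylperoxidation cascade. 18 comes from cage carbinol 14 by C27 deoxygenation and allyl-to-prenyl cross-metathesis.
2. The strategy rests on the cage methine C7, which is bonded to C6, to C8 (CMe2) and to C27, while C8 is also bonded to the benzoyl-bearing C1. This is the imprint of a C5 prenyl olefin attacked at C7 by an electrophilic C27 that is already tied through C28 to quaternary C3.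
3. Key disconnection: C7–C27 and C1–C8 of 14 are cut together, giving monocyclic aldehyde enol 12 (Prins–enol cascade).
4. 12 comes from gem-diprenyl trione 6: C28 by Pd-catalysed branched opening of 2-isopropenyloxirane, C3 by Pd-catalysed allylation, then alcohol oxidation. 6 comes from 2,4,6-trihydroxybenzophenone with a temporary formyl block on C3.
5. Ring order: dearomatised six-membered ring (step 2); seven-membered ring C3–C4–C5–C6–C7–C27–C28, then six-membered ring C1–C9–C5–C6–C7–C8 (both step 8); 1,2-dioxepane (step 12).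

Key step: step 8

Atom labels used throughout: ring C1(benzoyl)–C2(=O)–C3–C4(=O)–C5–C9(=O); bridge C5–C6H2–C7H–C8Me2–C1; bridge C7–C27–C28–C3; C29 is the isopropenyl or peroxy carbon on C28; C1′–C3′ is the C3 side chain.
Assumption: the (R,R)-ligand is taken to induce (R)-C28 in step 5; if this sense proves opposite, the mirror-image ligand is used in that step. In step 6 the ligand enantiomer is chosen to deliver (S)-C3.

**Route**

Step 1
Reactants: 1 2,4,6-trihydroxybenzophenone
Product: 3 3-benzoyl-2,4,6-trihydroxybenzaldehyde, via Vilsmeier iminium chloride 2 (not isolated)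
Conditions: POCl3 (1.1 equiv), DMF, EtOAc, 0 °C to rt; then H2O, 50 °C
Reagents that add atoms: N,N-dimethylformamide CN(C)C=O; water O
Why: Vilsmeier–Haack formylation of the electron-rich ring should stop at the deactivated mono-aldehyde, and the formyl group blocks C3 so that step 2 can only dialkylate C5.

Step 2
Reactants: 3 3-benzoyl-2,4,6-trihydroxybenzaldehyde; 4 prenyl bromide
Product: 5 3-benzoyl-2,4-dihydroxy-5,5-bis(3-methylbut-2-en-1-yl)-6-oxocyclohexa-1,3-diene-1-carbaldehyde
Conditions: prenyl bromide (2.3 equiv), NaOMe (3.3 equiv), MeOH, 0 °C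
Reagents that add atoms: prenyl bromide CC(C)=CCBr
Why: Dearomatising C-alkylation of the acylphloroglucinol phenolate (gem-dialkylation as in the syncarpic acid series) should put both prenyl groups on C5, the only ring carbon that carries no acyl group.

Step 3
Reactants: 5 3-benzoyl-2,4-dihydroxy-5,5-bis(3-methylbut-2-en-1-yl)-6-oxocyclohexa-1,3-diene-1-carbaldehyde
Product: 6 4-benzoyl-3,5-dihydroxy-6,6-bis(3-methylbut-2-en-1-yl)cyclohexa-2,4-dien-1-one
Conditions: 2 M NaOH, MeOH, 45 °C, argon; then cold 1 M HCl to pH 3
Reagents that add atoms: none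
Why: Retro-Claisen deformylation (the classical removal of a hydroxymethylene blocking group) should free C3–H, because hydroxide attacks the formyl carbon much faster than the conjugated benzoyl group.

Step 4
Reactants: 7 methacrolein
Product: 8 rac-2-(prop-1-en-2-yl)oxirane
Conditions: Me3SI, NaH, DMSO/THF, 0 °C; distillation
Reagents that add atoms: trimethylsulfonium iodide C[S+](C)C.[I-]
Why: Corey–Chaykovsky epoxidation, in which dimethylsulfonium methylide adds 1,2 to the enal, should give the vinyl oxirane; the racemate suffices because both enantiomers pass through an equilibrating π-allyl complex in step 5.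

Step 5
Reactants: 6 4-benzoyl-3,5-dihydroxy-6,6-bis(3-methylbut-2-en-1-yl)cyclohexa-2,4-dien-1-one; 8 rac-2-(prop-1-en-2-yl)oxirane
Product: 9 4-benzoyl-3,5-dihydroxy-2-[(2R)-1-hydroxy-3-methylbut-3-en-2-yl]-6,6-bis(3-methylbut-2-en-1-yl)cyclohexa-2,4-dien-1-one
Conditions: Pd2(dba)3·CHCl3 (2.5 mol%), (R,R)-DACH-phenyl Trost ligand (7.5 mol%), 8 (1.2 equiv), CH2Cl2, rt
Reagents that add atoms: rac-2-(prop-1-en-2-yl)oxirane CC(=C)C1CO1
Why: Dynamic kinetic asymmetric allylic alkylation with a vinyl epoxide (Tsuji–Trost type) should work because zerovalent palladium opens the oxirane to a 2-methyl π-allyl alkoxide, the alkoxide deprotonates the C3–H enol and hydrogen bonding delivers C3 to the branched terminus, with the ligand setting (R)-C28 as the only new stereocentre.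

Step 6
Reactants: 9 4-benzoyl-3,5-dihydroxy-2-[(2R)-1-hydroxy-3-methylbut-3-en-2-yl]-6,6-bis(3-methylbut-2-en-1-yl)cyclohexa-2,4-dien-1-one; 10 allyl acetate
Product: 11 (4S)-2-benzoyl-3-hydroxy-4-[(2R)-1-hydroxy-3-methylbut-3-en-2-yl]-6,6-bis(3-methylbut-2-en-1-yl)-4-(prop-2-en-1-yl)cyclohex-2-ene-1,5-dione
Conditions: Pd2(dba)3·CHCl3 (2.5 mol%), DACH-phenyl Trost ligand (7.5 mol%, the enantiomer that furnishes 11), allyl acetate (1.2 equiv), Et3N, CH2Cl2, 0 °C
Reagents that add atoms: allyl acetate CC(=O)OCC=C
Why: Tsuji–Trost asymmetric allylic alkylation at C3, the only nucleophilic ring carbon without an acyl group, should create the quaternary centre, with the chiral pocket choosing the enolate face so that C3 becomes (S) (the neighbouring C28 centre offers little bias of its own) and any minor diastereomer to be removed by chromatography.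

Step 7
Reactants: 11 (4S)-2-benzoyl-3-hydroxy-4-[(2R)-1-hydroxy-3-methylbut-3-en-2-yl]-6,6-bis(3-methylbut-2-en-1-yl)-4-(prop-2-en-1-yl)cyclohex-2-ene-1,5-dione
Product: 12 (2R)-2-[(1S)-3-benzoyl-2-hydroxy-5,5-bis(3-methylbut-2-en-1-yl)-4,6-dioxo-1-(prop-2-en-1-yl)cyclohex-2-en-1-yl]-3-methylbut-3-enal
Conditions: Dess–Martin periodinane (1.1 equiv), CH2Cl2, 0 °C, 30 min; used crude
Reagents that add atoms: none
Why: Dess–Martin oxidation of the primary alcohol is chosen because its non-basic medium should leave the α-stereogenic β,γ-unsaturated aldehyde unepimerised and unconjugated, and the electron-poor vinylogous-acid enol and the olefins should not react at 0 °C with a slight excess of oxidant.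

Step 8
Reactants: 12 (2R)-2-[(1S)-3-benzoyl-2-hydroxy-5,5-bis(3-methylbut-2-en-1-yl)-4,6-dioxo-1-(prop-2-en-1-yl)cyclohex-2-en-1-yl]-3-methylbut-3-enal
Product: 14 (1R,3R,5S,7S,27S,28R)-1-benzoyl-27-hydroxy-8,8-dimethyl-5-(3-methylbut-2-en-1-yl)-3-(prop-2-en-1-yl)-28-(prop-1-en-2-yl)homoadamantane-2,4,9-trione, via bicyclic C8 carbocation 13 (not isolated)
Conditions: Me2AlCl (3.0 equiv), CH2Cl2, −78 to −20 °C; then 1 M HCl
Reagents that add atoms: none
Why: Proposed new method: one equivalent of Me2AlCl converts the enol into a chelated chloro(methyl)aluminium enolate (methane is lost), a second binds the C27 aldehyde, the C5 prenyl group cis to the C28 chain attacks through its less substituted olefin carbon C7 (C7–C27) and the tertiary C8 cation 13, held over the enolate, is captured at C1 (C1–C8), which leaves the non-enolisable cage trione. The closest known reaction types are Me2AlCl-promoted intramolecular Prins and carbonyl-ene cyclisations of olefinic aldehydes, Prins cyclisations terminated by carbon π-nucleophiles and acid-mediated cation–enol C-alkylations that build type A acylphloroglucinol cores; their union into one step that forms a homoadamantane has no precedent. The seven-membered ring C3–C4–C5–C6–C7–C27–C28 closes 7-exo-trig at the carbonyl (the C7=C8 bond is also exocyclic to it) between two cis 1,3-disposed groups of the six-membered ring, and the six-membered ring C1–C9–C5–C6–C7–C8 closes by attack of the ring enolate carbon on the exocyclic cation (6-enolendo). C5 follows from C3 because only the prenyl group on the face of the C28 chain reaches C27, C7 and C1 follow from the cage because only the adduct with C8 directed over the enolate can close (the other can revert by retro-Prins fragmentation of the γ-cationic alkoxide), and C27 is expected (S) from an open antiperiplanar approach that keeps the aluminium-bound oxygen away from C8, but is erased in step 10. Carbon rather than oxygen capture is needed and is favoured because the enolate oxygens are tied to aluminium and a tertiary enol ether would re-ionise under the Lewis acid whereas the C1–C8 bond is irreversible; ene-type proton loss is disfavoured because the antiperiplanar oxygen cannot reach the C8 methyl hydrogens. C28, α to the aldehyde, must keep its configuration, which the low temperature and a Lewis acid that destroys adventitious protons should secure, and the C3 allyl group cannot compete because its attack on C27 would give only a primary or secondary cation.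

Step 9
Reactants: 14 (1R,3R,5S,7S,27S,28R)-1-benzoyl-27-hydroxy-8,8-dimethyl-5-(3-methylbut-2-en-1-yl)-3-(prop-2-en-1-yl)-28-(prop-1-en-2-yl)homoadamantane-2,4,9-trione
Product: 15 O-phenyl O-[(1R,3R,5S,7S,27S,28R)-1-benzoyl-8,8-dimethyl-5-(3-methylbut-2-en-1-yl)-2,4,9-trioxo-3-(prop-2-en-1-yl)-28-(prop-1-en-2-yl)homoadamantan-27-yl] carbonothioate
Conditions: PhOC(S)Cl (1.5 equiv), pyridine, DMAP (0.2 equiv), CH2Cl2, rt
Reagents that add atoms: O-phenyl chlorothionoformate S=C(Cl)Oc1ccccc1
Why: Thioacylation of the secondary C27 alcohol prepares the Barton–McCombie deoxygenation under neutral conditions, which avoid an alkoxide that could start retro-Claisen cleavage of the non-enolisable β-triketone.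

Step 10
Reactants: 15 O-phenyl O-[(1R,3R,5S,7S,27S,28R)-1-benzoyl-8,8-dimethyl-5-(3-methylbut-2-en-1-yl)-2,4,9-trioxo-3-(prop-2-en-1-yl)-28-(prop-1-en-2-yl)homoadamantan-27-yl] carbonothioate
Product: 16 (1R,3R,5S,7S,28R)-1-benzoyl-8,8-dimethyl-5-(3-methylbut-2-en-1-yl)-3-(prop-2-en-1-yl)-28-(prop-1-en-2-yl)homoadamantane-2,4,9-trione
Conditions: Bu3SnH (5 equiv, 0.5 M), AIBN (0.2 equiv), toluene, 90 °C
Reagents that add atoms: none
Why: Barton–McCombie radical deoxygenation should reduce C27 cleanly because concentrated stannane quenches the secondary radical before it can add to the neighbouring isopropenyl group (1,2-vinyl shift), and the C3 allyl group lies anti to C27 across C3–C28 and cannot be reached; no stereocentre is formed.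

Step 11
Reactants: 16 (1R,3R,5S,7S,28R)-1-benzoyl-8,8-dimethyl-5-(3-methylbut-2-en-1-yl)-3-(prop-2-en-1-yl)-28-(prop-1-en-2-yl)homoadamantane-2,4,9-trione; 17 2-methylbut-2-ene
Product: 18 (1R,3R,5S,7S,28R)-1-benzoyl-8,8-dimethyl-3,5-bis(3-methylbut-2-en-1-yl)-28-(prop-1-en-2-yl)homoadamantane-2,4,9-trione
Conditions: second-generation Grubbs catalyst RuCl2(=CHPh)(PCy3)(H2IMes) (10 mol%), 2-methylbut-2-ene/CH2Cl2 (1:1), 40 °C
Reagents that add atoms: 2-methylbut-2-ene CC=C(C)C
Why: Olefin cross-metathesis of the terminal allyl group with excess 2-methylbut-2-ene should give the prenyl group, since the 1,1-disubstituted isopropenyl and the trisubstituted C5 prenyl are spectators and ring closure onto the isopropenyl is disfavoured by the gauche torsion that the cage fixes between C1′ and C29.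

Step 12
Reactants: 18 (1R,3R,5S,7S,28R)-1-benzoyl-8,8-dimethyl-3,5-bis(3-methylbut-2-en-1-yl)-28-(prop-1-en-2-yl)homoadamantane-2,4,9-trione
Product: 19 triethylsilyl peroxide of the target: (1R,3R,5S,7S,28S,2′S)-cage trione with the 1,2-dioxepane C28–C29Me2–O–O–C2′H–C1′H2–C3 and a 2-(triethylsilylperoxy)propan-2-yl group on C2′
Conditions: Co(acac)2 (10 mol%), Et3SiH (2.5 equiv), O2 (1 atm), t-BuOOH (5 mol%), ClCH2CH2Cl, rt
Reagents that add atoms: dioxygen O=O; triethylsilane CC[SiH](CC)CC
Why: Isayama–Mukaiyama silylperoxidation with peroxyl radical cyclisation, the type known for cobalt-mediated diene peroxidations to 1,2-dioxanes, should apply: hydrogen-atom transfer to the 1,1-disubstituted olefin gives the C29 radical, O2 capture gives the peroxyl radical, this adds 7-exo to C2′ of the C3 prenyl group held gauche to it, and the tertiary C3′ radical takes up O2 and the silyl group; C2′ is set in the cyclisation and is expected (S), with the bulky C3′ group turned away from the C2 and C4 carbonyls.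

Step 13
Reactants: 19 triethylsilyl peroxide of the target
Product: 20 CNP0215795.1
Conditions: HF·pyridine, THF, 0 °C
Reagents that add atoms: none
Why: Fluoride-mediated O–Si cleavage of the silyl peroxide should free the hydroperoxide without touching the O–O bonds or the base-sensitive triketone.

**Compound list**
1 | 2,4,6-trihydroxybenzophenone | O=C(c1ccccc1)c1c(O)cc(O)cc1O | starting material
2 | N-[(3-benzoyl-2,4,6-trihydroxyphenyl)methylidene]-N-methylmethanaminium chloride (Vilsmeier iminium chloride) | C[N+](C)=Cc1c(O)cc(O)c(C(=O)c2ccccc2)c1O.[Cl-] | intermediate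
3 | 3-benzoyl-2,4,6-trihydroxybenzaldehyde | O=Cc1c(O)cc(O)c(C(=O)c2ccccc2)c1O | intermediate
4 | prenyl bromide (1-bromo-3-methylbut-2-ene) | CC(C)=CCBr | starting material
5 | 3-benzoyl-2,4-dihydroxy-5,5-bis(3-methylbut-2-en-1-yl)-6-oxocyclohexa-1,3-diene-1-carbaldehyde | CC(C)=CCC1(CC=C(C)C)C(=O)C(C=O)=C(O)C(C(=O)c2ccccc2)=C1O | intermediate
6 | 4-benzoyl-3,5-dihydroxy-6,6-bis(3-methylbut-2-en-1-yl)cyclohexa-2,4-dien-1-one | CC(C)=CCC1(CC=C(C)C)C(=O)C=C(O)C(C(=O)c2ccccc2)=C1O | intermediate
7 | methacrolein (2-methylprop-2-enal) | CC(=C)C=O | starting material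
8 | rac-2-(prop-1-en-2-yl)oxirane | CC(=C)C1CO1 | intermediate
9 | 4-benzoyl-3,5-dihydroxy-2-[(2R)-1-hydroxy-3-methylbut-3-en-2-yl]-6,6-bis(3-methylbut-2-en-1-yl)cyclohexa-2,4-dien-1-one | CC(C)=CCC1(CC=C(C)C)C(=O)C([C@H](CO)C(C)=C)=C(O)C(C(=O)c2ccccc2)=C1O | intermediate
10 | allyl acetate | CC(=O)OCC=C | starting material
11 | (4S)-2-benzoyl-3-hydroxy-4-[(2R)-1-hydroxy-3-methylbut-3-en-2-yl]-6,6-bis(3-methylbut-2-en-1-yl)-4-(prop-2-en-1-yl)cyclohex-2-ene-1,5-dione | CC(C)=CCC1(CC=C(C)C)C(=O)[C@@](CC=C)([C@H](CO)C(C)=C)C(O)=C(C(=O)c2ccccc2)C1=O | intermediate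
12 | (2R)-2-[(1S)-3-benzoyl-2-hydroxy-5,5-bis(3-methylbut-2-en-1-yl)-4,6-dioxo-1-(prop-2-en-1-yl)cyclohex-2-en-1-yl]-3-methylbut-3-enal (key-step precursor) | CC(C)=CCC1(CC=C(C)C)C(=O)[C@@](CC=C)([C@H](C=O)C(C)=C)C(O)=C(C(=O)c2ccccc2)C1=O | intermediate
13 | bicyclo[4.3.1] zwitterion after C7–C27 bond formation: tertiary C8 cation on C7, C27 alkoxide, enol intact (drawn without aluminium; configurations as in 14) | CC(C)=CC[C@]12C[C@@H]([C+](C)C)[C@H]([O-])[C@H](C(C)=C)[C@](CC=C)(C1=O)C(O)=C(C(=O)c1ccccc1)C2=O | intermediate
14 | (1R,3R,5S,7S,27S,28R)-1-benzoyl-27-hydroxy-8,8-dimethyl-5-(3-methylbut-2-en-1-yl)-3-(prop-2-en-1-yl)-28-(prop-1-en-2-yl)homoadamantane-2,4,9-trione (cage carbinol; OH on the C6 side of C27, isopropenyl on the C4 side of C28) | CC(C)=CC[C@]12C[C@@H]3[C@H](O)[C@H](C(C)=C)[C@](CC=C)(C1=O)C(=O)[C@](C(=O)c1ccccc1)(C2=O)C3(C)C | intermediate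
15 | O-phenyl O-[(1R,3R,5S,7S,27S,28R)-1-benzoyl-8,8-dimethyl-5-(3-methylbut-2-en-1-yl)-2,4,9-trioxo-3-(prop-2-en-1-yl)-28-(prop-1-en-2-yl)homoadamantan-27-yl] carbonothioate | CC(C)=CC[C@]12C[C@@H]3[C@H](OC(=S)Oc4ccccc4)[C@H](C(C)=C)[C@](CC=C)(C1=O)C(=O)[C@](C(=O)c1ccccc1)(C2=O)C3(C)C | intermediate
16 | (1R,3R,5S,7S,28R)-1-benzoyl-8,8-dimethyl-5-(3-methylbut-2-en-1-yl)-3-(prop-2-en-1-yl)-28-(prop-1-en-2-yl)homoadamantane-2,4,9-trione | CC(C)=CC[C@]12C[C@@H]3C[C@H](C(C)=C)[C@](CC=C)(C1=O)C(=O)[C@](C(=O)c1ccccc1)(C2=O)C3(C)C | intermediate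
17 | 2-methylbut-2-ene | CC=C(C)C | starting material
18 | (1R,3R,5S,7S,28R)-1-benzoyl-8,8-dimethyl-3,5-bis(3-methylbut-2-en-1-yl)-28-(prop-1-en-2-yl)homoadamantane-2,4,9-trione | CC(C)=CC[C@]12C[C@@H]3C[C@H](C(C)=C)[C@](CC=C(C)C)(C1=O)C(=O)[C@](C(=O)c1ccccc1)(C2=O)C3(C)C | intermediate
19 | triethylsilyl peroxide of the target, (1R,3R,5S,7S,28S,2′S): 1,2-dioxepane C28–C29Me2–O–O–C2′H–C1′H2–C3 with a 2-(triethylsilylperoxy)propan-2-yl group on C2′ | CC(C)=CC[C@]12C[C@@H]3C[C@@H]4C(C)(C)OO[C@H](C(C)(C)OO[Si](CC)(CC)CC)C[C@@]4(C1=O)C(=O)[C@](C(=O)c1ccccc1)(C2=O)C3(C)C | intermediate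
20 | CNP0215795.1, (1R,3R,5S,7S,28S,2′S): 1-benzoyl-8,8-dimethyl-5-prenyl homoadamantane-2,4,9-trione with the 1,2-dioxepane fused across C3–C28 and a 2-hydroperoxypropan-2-yl group on C2′ | CC(C)=CC[C@]12C[C@@H]3C[C@@H]4C(C)(C)OO[C@H](C(C)(C)OO)C[C@@]4(C1=O)C(=O)[C@](C(=O)c1ccccc1)(C2=O)C3(C)C | target

**Step count**
Total steps: 13. Longest linear sequence: 12 (steps 1–3 and 5–13 from 1; step 4 is a one-step side branch).

**Steps most likely to fail**

Step 8 (proposed cascade). The seven-membered closure may be too slow. In that case reversible parking of the enolate on the aldehyde (aldol at C1 or lactol formation), methyl transfer from the reagent to the aldehyde, or epimerisation at C28 may take over. Once formed, the C8 cation may also be lost by proton transfer or by capture at the C9 oxygen before it reaches C1.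

Step 12. The C29 peroxyl radical may be intercepted by cobalt and silane before the slow 7-exo closure. The peroxyl addition to C2′ may show poor facial selectivity, and the C5 prenyl group may be over-peroxidised. Fallback that separates peroxide installation from ring closure: from 18, the same cobalt system is run under interception conditions (more silane and cobalt, 0 °C), so that only the isopropenyl group reacts and the open-chain tertiary triethylsilyl peroxide F1 results. HF·pyridine should free the tertiary hydroperoxide F2. A metal-free radical chain (di-tert-butyl hyponitrite as initiator, O2, benzene, 30 °C) then regenerates the peroxyl radical with no fast trap present, so that it can cyclise onto C2′. The C3′ radical takes up O2 and abstracts hydrogen from further hydroperoxide, which gives 20 directly.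

Step 6. Facial selection at C3 may be poor if the catalyst and the existing C28 centre are mismatched, and C-allylation of the hindered enol may be slow enough for O-allylation to persist. Fallback that reverses the order of the two palladium alkylations: from 6, an achiral allylation (Pd(PPh3)4, allyl acetate, Et3N, THF) should give the 3-allyl trione F3. A single opening of epoxide 8 by F3 under the step 5 conditions, with the chiral ligand, then forms C3 and C28 together in one catalyst-controlled event. The route is rejoined at 11.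

Further compounds
F1 | step 12 | open-chain silyl peroxide: cage of 18 with a 2-(triethylsilylperoxy)propan-2-yl group on C28 and both prenyl groups intact | CC(C)=CC[C@]12C[C@@H]3C[C@H](C(C)(C)OO[Si](CC)(CC)CC)[C@](CC=C(C)C)(C1=O)C(=O)[C@](C(=O)c1ccccc1)(C2=O)C3(C)C
F2 | step 12 | tertiary hydroperoxide: cage of 18 with a 2-hydroperoxypropan-2-yl group on C28 | CC(C)=CC[C@]12C[C@@H]3C[C@H](C(C)(C)OO)[C@](CC=C(C)C)(C1=O)C(=O)[C@](C(=O)c1ccccc1)(C2=O)C3(C)C
F3 | step 6 | 4-benzoyl-3,5-dihydroxy-6,6-bis(3-methylbut-2-en-1-yl)-2-(prop-2-en-1-yl)cyclohexa-2,4-dien-1-one | CC(C)=CCC1(CC=C(C)C)C(=O)C(CC=C)=C(O)C(C(=O)c2ccccc2)=C1O
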